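**Strategy.** Everything rests on replacing the unfunctionalised C12–C13 bond of the 25-membered lactone ring (C1 = carbonyl carbon, C24 on the ring oxygen) by a sulfonyl bridge. A Ramberg–Bäcklund extrusion on the resulting 26-membered sulfone lactone, 1-oxa-14-thiacyclohexacosan-2-one 14,14-dioxide, expels SO2, joins the two sulfur-bound carbons as the C12=C13 alkene and contracts the ring to 25 atoms in one operation; hydrogenation then gives the target. The precursor is built in three steps: mid-chain C–S bond by thiolate alkylation, ring closure at the ester bond by Yamaguchi lactonisation, so that no ester meets sulfide or aqueous base beforehand, and oxidation of sulfur last.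

Key step: step 4

Remark: 12-sulfanyldodecanoic acid 1 and 12-bromododecan-1-ol 2 are taken as purchased materials.
Remark on locants: Cn in the text counts the chain from the carbonyl carbon (C1) to the oxygen-bearing carbon (C24); the ring names count from oxygen, so chain carbon Cn is ring atom n+1, and in the 26-membered sulfur rings n+2 beyond sulfur.

Step 1
Reactants: 1 12-sulfanyldodecanoic acid; 2 12-bromododecan-1-ol
Product: 3 12-[(12-hydroxydodecyl)sulfanyl]dodecanoic acid
Conditions: NaOH (2.05 equiv), degassed EtOH/H2O, N2, reflux; then aq. HCl
Reagents that add atoms: none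
Why: Thiolate S-alkylation of a primary bromide (SN2, the sulfur counterpart of the Williamson reaction) should be clean because the thiolate of 1 is far more nucleophilic in a protic medium than carboxylate, hydroxide or the alcohol of 2, and exclusion of air keeps the thiol from coupling to disulfide.

Step 2
Reactants: 3 12-[(12-hydroxydodecyl)sulfanyl]dodecanoic acid
Product: 5 1-oxa-14-thiacyclohexacosan-2-one, via Yamaguchi mixed anhydride 4 (not isolated)
Conditions: 2,4,6-Cl3C6H2COCl, Et3N, THF, rt; then slow addition to DMAP, toluene, reflux (high dilution, ca. 1 mM)
Reagents that add atoms: none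
Why: In this Yamaguchi macrolactonisation the carboxyl group is activated as mixed anhydride 4 and, under DMAP acyl-transfer catalysis at high dilution, the terminal hydroxyl should close the unstrained 26-membered ring, the dialkyl sulfide being inert to the acylating agent.

Step 3
Reactants: 5 1-oxa-14-thiacyclohexacosan-2-one
Product: 7 1-oxa-14-thiacyclohexacosan-2-one 14,14-dioxide, via sulfoxide 6 (not isolated)
Conditions: mCPBA (2.3 equiv), CH2Cl2, 0 °C to rt
Reagents that add atoms: mCPBA (3-chloroperoxybenzoic acid), O=C(OO)c1cccc(Cl)c1
Why: Peracid oxidation of a dialkyl sulfide runs stepwise through sulfoxide 6 to the sulfone, and the saturated lactone offers nothing else that mCPBA attacks.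

Step 4
Reactants: 7 1-oxa-14-thiacyclohexacosan-2-one 14,14-dioxide
Product: 12 (E)-1-oxacyclopentacos-13-en-2-one, via 13-bromo sulfone 8 (not isolated), via 15-bromo sulfone 9 (not isolated), via cis-episulfone 10 (not isolated), via trans-episulfone 11 (not isolated)
Conditions: KOH/Al2O3 (excess), CBr2F2, t-BuOH/CH2Cl2, 5 °C to rt
Reagents that add atoms: none
Why: Hydroxide on the alumina surface removes a proton next to the sulfonyl group, the carbanion takes bromine from CBr2F2 (giving 8 or 9, which converge), a second deprotonation at the other sulfur-bound carbon displaces bromide in a 1,3-fashion to close the thiirane 1,1-dioxide (10, which base can epimerise to 11), and cheletropic loss of SO2 leaves the alkene between ring atoms 13 and 14, that is C12=C13 of the chain. This is the Ramberg–Bäcklund reaction with in situ halogenation, known for unactivated di-primary dialkyl sulfones and for ring contraction of macrocyclic sulfones; CBr2F2 is chosen as halogen donor because bromide is displaced quickly, so the α-bromo sulfone should cyclise before it can be halogenated a second time. The only ring closed by bond formation is the three-membered episulfone (3-exo-tet); the 25-membered lactone ring is not cyclised but arises by contraction of the 26-membered ring when sulfur leaves. No stereocentre remains in the product; stereospecific loss of SO2 from the more stable trans-episulfone 11 should give the E alkene, and the alkene geometry carries no weight because step 5 removes the double bond. The step needs bromination at the two sulfur-bound CH2 groups and not at the CH2 next to the lactone carbonyl (chain C2), and it needs the lactone to outlast the base; fast proton transfer to sulfonyl-stabilised carbanions followed by irreversible ring closure should secure the first, and solid-supported KOH in t-BuOH/CH2Cl2, which keeps dissolved hydroxide low, the second.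

Step 5
Reactants: 12 (E)-1-oxacyclopentacos-13-en-2-one
Product: 13 24-tetracosanolide (1-oxacyclopentacosan-2-one)
Conditions: H2 (1 atm), 10% Pd/C, EtOAc, rt
Reagents that add atoms: none
Why: Heterogeneous catalytic hydrogenation should saturate the unhindered 1,2-dialkyl alkene, whatever its geometry, under mild conditions that leave the lactone untouched, and no stereocentre is involved.

**Compound list**

1 | 12-sulfanyldodecanoic acid (12-mercaptododecanoic acid) | OC(=O)CCCCCCCCCCCS | starting material
2 | 12-bromododecan-1-ol | OCCCCCCCCCCCCBr | starting material
3 | 12-[(12-hydroxydodecyl)sulfanyl]dodecanoic acid | OC(=O)CCCCCCCCCCCSCCCCCCCCCCCCO | intermediate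
4 | 12-[(12-hydroxydodecyl)sulfanyl]dodecanoic 2,4,6-trichlorobenzoic anhydride (Yamaguchi mixed anhydride) | OCCCCCCCCCCCCSCCCCCCCCCCCC(=O)OC(=O)c1c(Cl)cc(Cl)cc1Cl | intermediate (not isolated)
5 | 1-oxa-14-thiacyclohexacosan-2-one | O=C1CCCCCCCCCCCSCCCCCCCCCCCCO1 | intermediate
6 | 1-oxa-14-thiacyclohexacosan-2-one 14-oxide (racemic at sulfur) | O=C1CCCCCCCCCCCS(=O)CCCCCCCCCCCCO1 | intermediate (not isolated)
7 | 1-oxa-14-thiacyclohexacosan-2-one 14,14-dioxide | O=C1CCCCCCCCCCCS(=O)(=O)CCCCCCCCCCCCO1 | intermediate
8 | 13-bromo-1-oxa-14-thiacyclohexacosan-2-one 14,14-dioxide (racemic) | O=C1CCCCCCCCCCC(Br)S(=O)(=O)CCCCCCCCCCCCO1 | intermediate (not isolated)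
9 | 15-bromo-1-oxa-14-thiacyclohexacosan-2-one 14,14-dioxide (racemic) | O=C1CCCCCCCCCCCS(=O)(=O)C(Br)CCCCCCCCCCCO1 | intermediate (not isolated)
10 | cis-13-oxa-26-thiabicyclo[23.1.0]hexacosan-12-one 26,26-dioxide (racemic; ring-fusion hydrogens on the same face) | O=C1CCCCCCCCCC[C@H]2[C@@H](CCCCCCCCCCCO1)S2(=O)=O | intermediate (not isolated)
11 | trans-13-oxa-26-thiabicyclo[23.1.0]hexacosan-12-one 26,26-dioxide (racemic; ring-fusion hydrogens on opposite faces) | O=C1CCCCCCCCCC[C@H]2[C@H](CCCCCCCCCCCO1)S2(=O)=O | intermediate (not isolated)
12 | (E)-1-oxacyclopentacos-13-en-2-one | O=C1CCCCCCCCCC/C=C/CCCCCCCCCCCO1 | intermediate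
13 | 24-tetracosanolide (1-oxacyclopentacosan-2-one) | O=C1CCCCCCCCCCCCCCCCCCCCCCCO1 | target

**Count and risks**

Total step count: 5. Longest linear sequence: 5 steps (from 1 or 2 to 13).

Steps most likely to fail:

1. Step 4. Deprotonation and bromination may occur at the carbon next to the lactone carbonyl instead of next to sulfur, and hydroxide may open the lactone before the extrusion is complete. The fallback sets out from 5 and comes back at 12. It fixes the halogen next to sulfur before any base is present. N-Chlorosuccinimide in CH2Cl2 chlorinates a dialkyl sulfide only at a sulfur-bound carbon (Pummerer-type, through the chlorosulfonium and thionium ions). This should give 13-chloro-1-oxa-14-thiacyclohexacosan-2-one F1 and 15-chloro-1-oxa-14-thiacyclohexacosan-2-one F2. The crude pair would be oxidised with mCPBA to 13-chloro-1-oxa-14-thiacyclohexacosan-2-one 14,14-dioxide F3 and 15-chloro-1-oxa-14-thiacyclohexacosan-2-one 14,14-dioxide F4. KOtBu in THF at −78 °C to 0 °C, a hydroxide-free and poorly nucleophilic base, would then effect the classical Ramberg–Bäcklund contraction through 10 and 11 to 12. With no halogen donor present, any enolisation of the lactone would be reversible and harmless.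

2. Step 2. Intermolecular acyl transfer may outrun ring closure, so that chains grow to dimeric and oligomeric esters. The fallback sets out from 2 and comes back at 5. It closes the ring through sulfur instead of oxygen. 12-Bromododecan-1-ol 2 would be esterified with 12-bromododecanoic acid F5 (TsOH cat., toluene, Dean–Stark) to give 12-bromododecyl 12-bromododecanoate F6. Simultaneous slow addition of F6 and Na2S·9H2O to DMF at high dilution would then form both C–S bonds and deliver 5.

3. Step 5. Traces of sulfur- or bromine-containing residues carried over from step 4 may poison the palladium surface, so that saturation of the alkene stalls. The fallback sets out from 12 and comes back at 13. It is a metal-free reduction with diimide, generated from p-toluenesulfonyl hydrazide and NaOAc in refluxing THF/H2O, which transfers hydrogen to the alkene in a concerted step and does not touch the lactone. No new compound lies on its way.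

Steps 1 and 3 are routine functional-group chemistry on unhindered positions.

**Further compounds**

F1 | step 4 | 13-chloro-1-oxa-14-thiacyclohexacosan-2-one (racemic) | O=C1CCCCCCCCCCC(Cl)SCCCCCCCCCCCCO1
F2 | step 4 | 15-chloro-1-oxa-14-thiacyclohexacosan-2-one (racemic) | O=C1CCCCCCCCCCCSC(Cl)CCCCCCCCCCCO1
F3 | step 4 | 13-chloro-1-oxa-14-thiacyclohexacosan-2-one 14,14-dioxide (racemic) | O=C1CCCCCCCCCCC(Cl)S(=O)(=O)CCCCCCCCCCCCO1
F4 | step 4 | 15-chloro-1-oxa-14-thiacyclohexacosan-2-one 14,14-dioxide (racemic) | O=C1CCCCCCCCCCCS(=O)(=O)C(Cl)CCCCCCCCCCCO1
F5 | step 2 | 12-bromododecanoic acid | OC(=O)CCCCCCCCCCCBr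
F6 | step 2 | 12-bromododecyl 12-bromododecanoate | BrCCCCCCCCCCCC(=O)OCCCCCCCCCCCCBr
F0 | step 5 | none | none
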